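**Plan**

- Numbering: C7 is the benzylic carbinol carbon and C8 the methine that carries the methyl group and the aryloxy oxygen. Ring A is the 4-allyl-2,6-dimethoxyphenyl ether ring and ring B the 3,4,5-trimethoxyphenyl ring.
- Enabling feature: C7 is bonded only to C8, to C1 of ring B and to oxygen. A CHCl2 carbon inserted into a C8–B bond can collect exactly these three: C8 by migration, the aryl group from a Grignard reagent, and oxygen from the boron that remains.
- Retrosynthesis: C7–O is traced back to C7–B. C7–C8 and C7–C1 (ring B) are cut together, giving a C8 boronic ester, CH2Cl2 and the ring B Grignard reagent. The C8–O (ring A) bond is cut to a 1-chloroethyl boronic ester and the phenol, and the C8–CH3 bond of that ester to a (dichloromethyl)boronic ester and a methyl Grignard reagent.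
- Forward: C8 starts as the dichloromethyl carbon on boron and takes up the methyl group, then the aryloxide. A second dichloromethyl carbon, inserted into the C8–B bond, becomes C7 and takes up ring B, and oxidation then gives C7–OH. No ring is formed; both arenes are bought.
- Stereochemistry: one (S,S)-1,2-dicyclohexylethane-1,2-diol on boron selects the chloride that leaves in each boron-to-carbon shift. The remaining C–Cl bond is each time substituted with inversion and the final oxidation is retentive, which gives 8R and then 7R.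

Key step: step 5

Remark: the (S,S)-diol is assumed to direct both chloride-expelling shifts as it does for simple alkylboronic esters (chloride carbon R when Cl > migrated carbon > B), also with an aryloxy group next to boron.

**Route**

Step 1
Reactants: 1 diisopropyl (dichloromethyl)boronate; 2 (1S,2S)-1,2-dicyclohexylethane-1,2-diol
Product: 3 (4S,5S)-4,5-dicyclohexyl-2-(dichloromethyl)-1,3,2-dioxaborolane
Conditions: Et2O, rt; then i-PrOH and solvent removed under vacuum
Reagents that add atoms: none
Why: transesterification of an acyclic boronic ester by a 1,2-diol is driven by ring formation and by removal of the volatile isopropanol, and leaves the diol stereocentres untouched.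

Step 2
Reactants: 3 (4S,5S)-4,5-dicyclohexyl-2-(dichloromethyl)-1,3,2-dioxaborolane
Product: 5 (4S,5S)-2-[(1R)-1-chloroethyl]-4,5-dicyclohexyl-1,3,2-dioxaborolane, via chloromagnesium borate 4 (not isolated)
Conditions: MeMgCl, THF, −78 °C; then ZnCl2, −78 °C → rt
Reagents that add atoms: methylmagnesium chloride C[Mg]Cl
Why: Matteson homologation with the order of addition reversed, in which MeMgCl adds to boron to give borate 4 (the same ate complex a methylboronic ester and LiCHCl2 would give, because the C2-symmetric diol makes both faces of boron equivalent) and the ZnCl2-assisted shift of methyl from boron to carbon expels the chloride that the (S,S)-diol selects, so the (1R)-chloride should form while ZnCl2 binds the free chloride that would epimerise it.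

Step 3
Reactants: 5 (4S,5S)-2-[(1R)-1-chloroethyl]-4,5-dicyclohexyl-1,3,2-dioxaborolane; 6 4-allyl-2,6-dimethoxyphenol
Product: 9 (4S,5S)-2-[(1S)-1-(4-allyl-2,6-dimethoxyphenoxy)ethyl]-4,5-dicyclohexyl-1,3,2-dioxaborolane, via sodium phenoxide 7 (not isolated), via sodium aryloxyborate 8 (not isolated)
Conditions: 6 (slight excess over NaH), NaH, THF, 0 °C; then 5, THF/DMSO, 0 °C → rt
Reagents that add atoms: none
Why: substitution of an α-chloro boronic ester by an oxygen nucleophile, in which the aryloxide binds to boron and shifts to carbon anti to the C–Cl bond, so C8 is inverted to the (1S)-aryloxy ester; keeping the phenol in slight excess ensures no base stronger than the phenoxide is present to move the allyl double bond into conjugation.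

Step 4
Reactants: 10 5-bromo-1,2,3-trimethoxybenzene
Product: 11 3,4,5-trimethoxyphenylmagnesium bromide
Conditions: Mg turnings, I2 (cat.), THF, rt → 50 °C
Reagents that add atoms: magnesium [Mg]
Why: Grignard reagent formation by insertion of magnesium into an aryl bromide, routine for this electron-rich bromide; the titrated THF solution is used directly.

Step 5
Reactants: 9 (4S,5S)-2-[(1S)-1-(4-allyl-2,6-dimethoxyphenoxy)ethyl]-4,5-dicyclohexyl-1,3,2-dioxaborolane; 12 dichloromethane; 11 3,4,5-trimethoxyphenylmagnesium bromide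
Product: 17 (4S,5S)-2-[(1R,2R)-2-(4-allyl-2,6-dimethoxyphenoxy)-1-(3,4,5-trimethoxyphenyl)propyl]-4,5-dicyclohexyl-1,3,2-dioxaborolane, via (dichloromethyl)lithium 13 (not isolated), via lithium borate 14 (not isolated), via α-chloro boronic ester 15 (not isolated), via bromomagnesium arylborate 16 (not isolated)
Conditions: CH2Cl2, n-BuLi, THF, −100 °C; then 9; ZnCl2, −100 °C → rt; then 11 (excess over ZnCl2), −78 °C → rt
Reagents that add atoms: none
Why: LiCHCl2 (13), made in the flask from 12, adds to the boron of 9 to give borate 14, and with ZnCl2 the 1-aryloxyethyl group shifts from boron to the dichloromethyl carbon with retention at C8 and loss of one chloride, forming C7–C8 in the α-chloro boronic ester 15. The Grignard reagent 11 then adds to boron to give borate 16, and the 3,4,5-trimethoxyphenyl group shifts to C7 anti to the remaining C–Cl bond, forming the bond from C7 to C1 of ring B with inversion. The closest known reactions are the Matteson homologation of α-alkoxy boronic esters and the Grignard substitution of the resulting α-chloro boronic esters, here run in one flask; no ring is closed. The new stereocentre C7 is controlled by the (S,S)-diol on boron, which decides which diastereotopic chloride leaves in the first shift (1R in 15), and the stereospecific inversion in the second shift then gives 7R in 17, while C8 is carried through unchanged. The step needs 1,2-migration to win over β-elimination of the ring A aryloxide from borate 16 and over chloride-induced epimerisation of 15. This should be secured by chloride on C7 being a far better leaving group than the electron-rich aryloxide on C8, by the low temperature of the Grignard addition and by ZnCl2 as chloride sink.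

Step 6
Reactants: 17 (4S,5S)-2-[(1R,2R)-2-(4-allyl-2,6-dimethoxyphenoxy)-1-(3,4,5-trimethoxyphenyl)propyl]-4,5-dicyclohexyl-1,3,2-dioxaborolane
Product: 18 (1R,2R)-2-(4-allyl-2,6-dimethoxyphenoxy)-1-(3,4,5-trimethoxyphenyl)propan-1-ol (CNP0320712.1)
Conditions: 30% H2O2, NaOH, THF/H2O, 0 °C → rt
Reagents that add atoms: hydrogen peroxide OO
Why: alkaline hydrogen peroxide oxidation of a boronic ester, an oxidative shift of C7 from boron to oxygen with retention, should turn the (7R)-boronic ester into the (7R)-alcohol and release diol 2 for recovery; the terminal alkene and the aryl ethers are inert to these conditions.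

**Compound list**

1 | diisopropyl (dichloromethyl)boronate [(dichloromethyl)bis(propan-2-yloxy)borane] | CC(C)OB(OC(C)C)C(Cl)Cl | starting material
2 | (1S,2S)-1,2-dicyclohexylethane-1,2-diol | O[C@@H](C1CCCCC1)[C@@H](O)C1CCCCC1 | starting material
3 | (4S,5S)-4,5-dicyclohexyl-2-(dichloromethyl)-1,3,2-dioxaborolane | ClC(Cl)B1O[C@@H](C2CCCCC2)[C@H](C2CCCCC2)O1 | intermediate
4 | chloromagnesium (4S,5S)-4,5-dicyclohexyl-2-(dichloromethyl)-2-methyl-1,3,2-dioxaborolan-2-uide | Cl[Mg+].C[B-]1(C(Cl)Cl)O[C@@H](C2CCCCC2)[C@H](C2CCCCC2)O1 | intermediate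
5 | (4S,5S)-2-[(1R)-1-chloroethyl]-4,5-dicyclohexyl-1,3,2-dioxaborolane | C[C@H](Cl)B1O[C@@H](C2CCCCC2)[C@H](C2CCCCC2)O1 | intermediate
6 | 4-allyl-2,6-dimethoxyphenol | C=CCc1cc(OC)c(O)c(OC)c1 | starting material
7 | sodium 4-allyl-2,6-dimethoxyphenoxide | [Na+].C=CCc1cc(OC)c([O-])c(OC)c1 | intermediate
8 | sodium (4S,5S)-2-(4-allyl-2,6-dimethoxyphenoxy)-2-[(1R)-1-chloroethyl]-4,5-dicyclohexyl-1,3,2-dioxaborolan-2-uide | [Na+].C=CCc1cc(OC)c(O[B-]2(O[C@@H](C3CCCCC3)[C@H](C3CCCCC3)O2)[C@H](C)Cl)c(OC)c1 | intermediate
9 | (4S,5S)-2-[(1S)-1-(4-allyl-2,6-dimethoxyphenoxy)ethyl]-4,5-dicyclohexyl-1,3,2-dioxaborolane | C=CCc1cc(OC)c(O[C@H](C)B2O[C@@H](C3CCCCC3)[C@H](C3CCCCC3)O2)c(OC)c1 | intermediate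
10 | 5-bromo-1,2,3-trimethoxybenzene | COc1cc(Br)cc(OC)c1OC | starting material
11 | 3,4,5-trimethoxyphenylmagnesium bromide | COc1cc([Mg]Br)cc(OC)c1OC | intermediate
12 | dichloromethane | ClCCl | starting material
13 | (dichloromethyl)lithium | [Li]C(Cl)Cl | intermediate
14 | lithium (4S,5S)-2-[(1S)-1-(4-allyl-2,6-dimethoxyphenoxy)ethyl]-4,5-dicyclohexyl-2-(dichloromethyl)-1,3,2-dioxaborolan-2-uide | [Li+].C=CCc1cc(OC)c(O[C@H](C)[B-]2(C(Cl)Cl)O[C@@H](C3CCCCC3)[C@H](C3CCCCC3)O2)c(OC)c1 | intermediate
15 | (4S,5S)-2-[(1R,2R)-2-(4-allyl-2,6-dimethoxyphenoxy)-1-chloropropyl]-4,5-dicyclohexyl-1,3,2-dioxaborolane | C=CCc1cc(OC)c(O[C@H](C)[C@H](Cl)B2O[C@@H](C3CCCCC3)[C@H](C3CCCCC3)O2)c(OC)c1 | intermediate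
16 | bromomagnesium (4S,5S)-2-[(1R,2R)-2-(4-allyl-2,6-dimethoxyphenoxy)-1-chloropropyl]-4,5-dicyclohexyl-2-(3,4,5-trimethoxyphenyl)-1,3,2-dioxaborolan-2-uide | Br[Mg+].C=CCc1cc(OC)c(O[C@H](C)[C@H](Cl)[B-]2(c3cc(OC)c(OC)c(OC)c3)O[C@@H](C3CCCCC3)[C@H](C3CCCCC3)O2)c(OC)c1 | intermediate
17 | (4S,5S)-2-[(1R,2R)-2-(4-allyl-2,6-dimethoxyphenoxy)-1-(3,4,5-trimethoxyphenyl)propyl]-4,5-dicyclohexyl-1,3,2-dioxaborolane | C=CCc1cc(OC)c(O[C@H](C)[C@H](B2O[C@@H](C3CCCCC3)[C@H](C3CCCCC3)O2)c2cc(OC)c(OC)c(OC)c2)c(OC)c1 | intermediate
18 | (1R,2R)-2-(4-allyl-2,6-dimethoxyphenoxy)-1-(3,4,5-trimethoxyphenyl)propan-1-ol | C=CCc1cc(OC)c(O[C@H](C)[C@H](O)c2cc(OC)c(OC)c(OC)c2)c(OC)c1 | target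

**Step count**

Total steps: 6. Longest linear sequence: 5 steps (steps 1, 2, 3, 5, 6); step 4 prepares the Grignard reagent that joins in step 5.

**Steps most likely to fail**

1. Step 5. β-Elimination of the ring A aryloxide from the aryl borate, or chloride-mediated epimerisation at C7 before the aryl shift, may outrun the 1,2-migration. The fallback leaves boron chemistry and sets out from phenol 6, using Grignard reagent 11. Mitsunobu etherification of 6 with ethyl (S)-lactate (PPh3, DIAD, THF, 0 °C → rt) should give, with inversion, ethyl (2R)-2-(4-allyl-2,6-dimethoxyphenoxy)propanoate F1. MeNHOMe·HCl and i-PrMgCl (THF, −20 °C) should convert it into (2R)-2-(4-allyl-2,6-dimethoxyphenoxy)-N-methoxy-N-methylpropanamide F2. Single addition of 11 (THF, 0 °C) should then give (2R)-2-(4-allyl-2,6-dimethoxyphenoxy)-1-(3,4,5-trimethoxyphenyl)propan-1-one F3. Felkin–Anh reduction of this ketone with LiBH(s-Bu)3 (THF, −78 °C), hydride arriving anti to the aryloxy group, should give the threo alcohol, so the fallback comes back to the route at target 18.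

2. Step 3. Substitution by the hindered, weakly nucleophilic 2,6-dimethoxyphenoxide at the crowded boron may be slow, so that chloride exchange erodes the configuration at C8. The fallback changes the leaving group and the way C8 is built, and sets out from diol 2. Condensation of 2 with methylboronic acid (Et2O, MgSO4, rt) should give (4S,5S)-4,5-dicyclohexyl-2-methyl-1,3,2-dioxaborolane F4. Homologation with CH2Br2 and LiN(i-Pr)2, the base being added to the mixture of both in THF at −78 °C and the mixture then warmed to rt, should give (4S,5S)-2-[(1R)-1-bromoethyl]-4,5-dicyclohexyl-1,3,2-dioxaborolane F5. The more reactive bromide is then displaced by sodium phenoxide 7 in THF at 0 °C without DMSO, with inversion, and the fallback comes back to the route at 9.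

3. Step 6. Slow attack of hydroperoxide at the hindered boron may let base-induced β-elimination of the aryloxide, or base-mediated migration of the allyl double bond, compete with oxidation. The fallback sets out from 17. KHF2 in MeOH/H2O should exchange the diol for fluoride and give potassium [(1R,2R)-2-(4-allyl-2,6-dimethoxyphenoxy)-1-(3,4,5-trimethoxyphenyl)propyl]trifluoroborate F6, with diol 2 recovered. Oxone (2KHSO5·KHSO4·K2SO4) in acetone/H2O at rt, for a few minutes only, should then oxidise the unhindered trifluoroborate with retention under near-neutral conditions. The fallback comes back to the route at target 18.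

**Further compounds**

F1 | step 5 | ethyl (2R)-2-(4-allyl-2,6-dimethoxyphenoxy)propanoate | C=CCc1cc(OC)c(O[C@H](C)C(=O)OCC)c(OC)c1
F2 | step 5 | (2R)-2-(4-allyl-2,6-dimethoxyphenoxy)-N-methoxy-N-methylpropanamide | C=CCc1cc(OC)c(O[C@H](C)C(=O)N(C)OC)c(OC)c1
F3 | step 5 | (2R)-2-(4-allyl-2,6-dimethoxyphenoxy)-1-(3,4,5-trimethoxyphenyl)propan-1-one | C=CCc1cc(OC)c(O[C@H](C)C(=O)c2cc(OC)c(OC)c(OC)c2)c(OC)c1
F4 | step 3 | (4S,5S)-4,5-dicyclohexyl-2-methyl-1,3,2-dioxaborolane | CB1O[C@@H](C2CCCCC2)[C@H](C2CCCCC2)O1
F5 | step 3 | (4S,5S)-2-[(1R)-1-bromoethyl]-4,5-dicyclohexyl-1,3,2-dioxaborolane | C[C@H](Br)B1O[C@@H](C2CCCCC2)[C@H](C2CCCCC2)O1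
F6 | step 6 | potassium [(1R,2R)-2-(4-allyl-2,6-dimethoxyphenoxy)-1-(3,4,5-trimethoxyphenyl)propyl]trifluoroborate | [K+].C=CCc1cc(OC)c(O[C@H](C)[C@H]([B-](F)(F)F)c2cc(OC)c(OC)c(OC)c2)c(OC)c1
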